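(The numbers in the tables stem from a simulated flask with made-up constants; noise was put on by code.)

Birch is the run to read first: its charge of 0.046 M is the 0.046 M of the set-ups asked about.

| flask | Dx | remark | time |
|---|---|---|---|
| birch | 0.046 M | run made earlier |  |
| elm | 0.023 M | run made earlier |  |
| oak | 0.035 M | run made earlier |  |
| south-west | 0.046 M | everything together in a closed stirred flask, run for 3.0 min | 3.0 min |
| south | 0.046 M | a tube with plug flow, the mixed feed as stated, residence time 3.0 min | 3.0 min |
| north | 0.046 M | one stirred flow tank at steady state, fed with the mixture as stated, mean residence time 3.0 min |  |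
| north-west | 0.046 M | one stirred flow tank at steady state, fed with the mixture as stated, mean residence time 9.00 min |  |

| run | time / min | Qo / % | Dx / % |
|---|---|---|---|
| birch | 0.500 | 8 | 88 |
| birch | 1.00 | 15 | 78 |
| birch | 1.50 | 20 | 72 |
| birch | 2.00 | 24 | 65 |
| birch | 2.50 | 28 | 65 |
| birch | 3.00 | 31 | 56 |
| elm | 0.250 | 3 | 97 |
| elm | 0.667 | 6 | 93 |
| elm | 1.33 | 9 | 87 |
| elm | 2.00 | 15 | 81 |
| elm | 3.00 | 22 | 73 |
| elm | 4.00 | 24 | 69 |
| oak | 0.667 | 9 | 90 |
| oak | 1.33 | 13 | 78 |
| oak | 2.00 | 20 | 75 |
| oak | 2.50 | 23 | 68 |
| oak | 3.00 | 26 | 65 |
| oak | 4.00 | 27 | 60 |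

(each reading ± 1.5 percentage points)

- in percentages every species weighs as the Dx in it: one Qo counts as two
- the stated concentrations are those of everything mixed, before any reaction; amounts are the same in each set-up
- the earlier runs were made in a closed, stirred flask
- a reading or a percentage of Qo counts all its forms, free or not
- a reading of Dx is of its free form alone

- the set-up with the highest amount of Qo at the outlet or at the end, in percent of the Dx put in ("none" if the first two lie within 2 percentage points) (south-west / south / north / north-west / none)
- amount of Qo at the outlet or at the end, in percent of the Dx put in, south-west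
- amount of Qo at the outlet or at the end, in percent of the Dx put in, south
- amount of Qo at the outlet or at the end, in percent of the Dx put in, north
- amount of Qo at the outlet or at the end, in percent of the Dx put in, north-west

Two times matter, and I compare them. One is the time the vessel gives, 3.0 min or 9.00 min. The other is the clock of the charge. After 1.00 min, birch holds 15% Qo with Dx at 78%. Dividing that rate by the squared mean Dx fraction gives, as a reading, a pace of 0.189 min⁻¹, so the clock is 5.28 min. Elm, at half the charge, reads 0.0916 min⁻¹ at 2.00 min, half the birch pace. So I take the step as second order in Dx, and this clock belongs to this charge.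

I count turnovers, the vessel time over the clock (the Damköhler number): 0.568 turnovers at 3.0 min. I take south-west and south to repeat birch. A tank works at its outlet Dx, so I take Qo as turnovers times the squared Dx fraction, with Dx and Qo summing to the whole:

| Set-up | Turnovers | My Qo |
|---|---|---|
| south-west, south | 0.568 | 31% |
| north | 0.568 | 28.8% |
| north-west | 1.70 | 47.3% |

Birch falls 13 percentage points short of the whole at 3.0 min, so I read both tank figures as high.

The forecast, for which the shortfall suggests that “free Dx is held reversibly by Qo”, names north-west and gives 30.5%, 30.5%, 24% and 39%, lower than mine in north and north-west.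

The flask gives north-west at 34.6%, ahead of south-west and south at 30.1% by 4.5 points, with north at 23.4%.

    Qo ⇌ Ky (K = 0.440, k = 0.00430 s⁻¹)
    Dx + Qo ⇌ Lx, settled at all times (K = 64.0 M⁻¹)
    2 Dx ⇌ Qo (K = 55.0 M⁻¹, k = 0.0360 M⁻¹ s⁻¹)

North's outlet holds Dx at 66.7%, so 0.568 turnovers times its squared fraction give 25.3%, against 23.4% in the flask. North-west's outlet holds Dx at 50.0%, so 1.70 turnovers give 42.5%, against 34.6%.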